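## Structural features

The target is the flavone 5,7-dihydroxy-2-(3,5-dihydroxy-4-methoxyphenyl)-6,8-dimethoxy-4H-chromen-4-one. A benzene ring A is fused through the C4a–C8a bond to a 4-pyranone ring C, and C2 of ring C carries the phenyl ring B through a single C2–C1' bond. There is no stereocentre, so every selectivity question is one of position. Ring A has no hydrogen: C5, C6, C7 and C8 carry OH, OMe, OH and OMe in strict alternation and C8a carries the ring oxygen O1. Ring B is a mirror-symmetric 3,5-dihydroxy-4-methoxyphenyl group. The fragile features are the four phenols, above all the electron-rich ring A, which is easily oxidised toward a 5,8-quinone; the alternating OH/OMe pattern cannot be set or repaired by selective methylation or demethylation at the end. The real difficulty is to assemble the fully substituted ring A with every oxygen already differentiated and to fuse ring C onto it in the right sense, since closure through the oxygen on the other side of C4a would give an isomeric chromone. The key step exploits the fact that, in an open-chain 1,3-diketone, the future C8a can be the only hydrogen-bearing carbon of a tetra-alkoxy ring A. It lies ortho to the acyl-bearing C4a and para to the C6 methoxyl, so an oxidative O1–C8a closure has one C–H to find on the most electron-rich part of the molecule.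

## Logic of the disconnections

12 from 10 (through 11). Four oxygen–carbon bonds to protecting groups are cut: the aryl O–CH2Ph bonds at O5 and O7 and the aryl O–acyl bonds at O3' and O5'. Ethers on ring A keep it electron-rich and esters on ring B make it electron-poor, and this contrast is what the anode has to read. Benzyl ethers are kept on ring A because they are donors and leave without touching methyl ethers; pivalates are kept on ring B because they are hindered enough to survive enolate chemistry. The demand is that methanolysis must not open the pyranone and hydrogenolysis must not saturate C2–C3; both are run in one flask.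

10 from 9. The O1–C8a bond is cut. This opens ring C to a 1,3-diketone and removes the fifth oxygen from ring A, which then needs only four oxygens on adjacent carbons and one C–H. The mapping was checked atom by atom: aryl C1, C2–O, C3–O, C4–O, C5–O and C6–H of 9 become C4a, C5–O, C6–O, C7–O, C8–O and C8a of 10. The forward step must form a C–O bond at that single C–H, on ring A and not ring B, without over-oxidising the product.

9 from 5 and 7 (through 8). The C2–C3 bond (flavone numbering) between the diketone methylene and the ring B carbonyl is cut. This divides the molecule into two aromatic halves of similar size, one a methyl ketone and one an activated acid. The forward step must acylate the ketone enolate on carbon, once only, without loss of the pivalates or of the benzyl ether ortho to the ketone.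

7 from 6. The two aryl O–pivaloyl bonds are cut, leading to a commercial acid. The forward step must acylate the phenols and leave the carboxyl group free.

5 from 4. The O–CH2Ph bond at the future O5 is cut. The forward step must alkylate a hydrogen-bonded ortho-hydroxy ketone on oxygen only.

4 from 3. The aryl C–O bond at the future C5 is cut back to a C–I bond. The forward step is a hydroxylation of a hindered aryl iodide beside an enolisable methyl ketone.

3 from 2. The C–I bond is cut. Because 2 is mirror-symmetric, its two free ring positions are equivalent and no regiochemical question arises. The forward step must iodinate the ring and not the acetyl methyl group, and stop after one iodine.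

2 from 1. The O–CH2Ph bond at the future O7 is cut. Compound 1 already holds three of the four ring A oxygens and the acetyl group para to the phenol, exactly where C4 must sit. Buying the acetyl group in place saves a step against acylating a benzylated syringol-derived phenol, and avoids a Lewis-acid acylation next to a benzyl ether.

## Other disconnections considered

Alternative 1: The cut is C8–C8a (with C4a–C5 made one step earlier), so ring A is built last from a squarate unit on a preformed 2-aryl-4-pyranone. The magnesium reagent from 2-[3,5-bis(benzyloxy)-4-methoxyphenyl]-5-iodo-4H-pyran-4-one A4 would add to 3-methoxy-4-(propan-2-yloxy)cyclobut-3-ene-1,2-dione A3 to give the racemic cyclobutenone A2. Heating A2 in toluene or xylene would open the four-membered ring electrocyclically; the ketene carbon would bond to the hydrogen-bearing pyranone carbon next to oxygen, and enolisation would give the 5,8-hydroquinone A1.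
- In its favour: the ring expansion is thermal, reagent-free and a well-established reaction class, so on mechanistic security it is better than the chosen plan. O5 and O8 emerge free while O6 and O7 are ethers, and the chelated 5-OH should allow selective methylation at O8.
- Against it here: the two carbonyls of A3 differ only in methyl versus isopropyl on the remote vinylogous oxygen, so little bias is expected and the wrong adduct would exchange the C6 and C7 substituents. The metalated pyranone is also an electrophile, and A1 is an air-sensitive para-hydroquinone.
- Comparison: the chosen plan takes its regiochemistry from the symmetry of 1 and from a single C–H, while this plan must win it at the squarate addition. After A1, three operations remain (O8 methylation, loss of isopropyl, loss of benzyl) against one, and A3 and A4 each need several steps, so step economy is worse.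

Alternative 2: The cuts are C4a–C4, C4–C3 and O1–C2, so ring C is assembled in one operation. 5-(Benzyloxy)-2-iodo-4,6-dimethoxybenzene-1,3-diol A6, carbon monoxide A8 and 1,3-bis(benzyloxy)-5-ethynyl-2-methoxybenzene A7 would react under zerovalent palladium with phosphine ligands and a secondary amine. Oxidative addition, insertion of A8, acyl–alkynyl coupling and closure by one of the two equivalent hydroxyls would give A5.
- In its favour: three bonds form in one step, which is better than the chosen plan in bond economy. A6 is symmetric, so it does not matter which hydroxyl closes. A5 needs only one hydrogenolysis, which equals the chosen end game. The reaction type is established, which is also better than the chosen plan.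
- Against it here: A6 is a hexasubstituted, very electron-rich aryl iodide with two free ortho hydroxyls. Oxidative addition should be slow, direct coupling without insertion of A8 (leading to a benzofuran) and five-membered closure (leading to an aurone) compete, and the iodoresorcinol is prone to deiodination and oxidation. A6 also needs all five ring A oxygens before the key step, so its preparation is long, and A8 is a toxic gas.
- Comparison: more convergent on paper, but the burden is shifted to a ring A fragment that is harder to make than 5. The overall step count is expected to be higher.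

Alternative 3: The cut is C7–C8, so ring A is folded from a chain on the pyranone. In the racemic keto ester A10 an equilibrating amidine or alkoxide base would deprotonate the methoxymethyl carbon through the vinylogous pyranone. That carbon would attack the terminal methyl ester, and enolisation would aromatise ring A to A9.
- In its favour: the alternating OH/OMe pattern is written into the chain, no protecting group is needed on ring A, and no redox step is involved. A9 needs only one hydrogenolysis, which equals the chosen end game. A Claisen-type closure is classical, which is better than the chosen plan in precedent for the reaction type.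
- Against it here: the C–H between the ketone and the ester of A10 is far more acidic than the methoxymethyl group. The stabilised enolate formed there deactivates the ester, so the closure must run through a minor anion. Retro-Claisen cleavage of the side chain and alkoxide attack on the pyranone compete.
- Comparison: A10 is a densely functionalised pyranone that would take many steps, so step economy is clearly worse. The chosen plan reaches its precursor from two commercial aromatics in six steps.

Key step: step 7

Assumption: 9 is drawn as the diketo tautomer although it should exist mainly as the hydrogen-bonded enol. No compound of the main route has a stereocentre.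

## Route

Step 1
Reactants: 1 1-(4-hydroxy-3,5-dimethoxyphenyl)ethan-1-one (acetosyringone)
Product: 2 1-[4-(benzyloxy)-3,5-dimethoxyphenyl]ethan-1-one
Conditions: BnBr, K2CO3, DMF, 60 °C
Reagents that add atoms: benzyl bromide, BrCc1ccccc1
Why: Williamson etherification of the only phenol; the phenoxide flanked by two methoxyls is hindered but should alkylate cleanly with a reactive benzylic halide in a dipolar aprotic solvent.

Step 2
Reactants: 2 1-[4-(benzyloxy)-3,5-dimethoxyphenyl]ethan-1-one
Product: 3 1-[4-(benzyloxy)-2-iodo-3,5-dimethoxyphenyl]ethan-1-one
Conditions: I2, AgO2CCF3, CH2Cl2, 0 °C to rt, dark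
Reagents that add atoms: iodine, II
Why: Electrophilic aromatic iodination by the acyl hypoiodite formed from I2 and the silver salt; the two free ring positions of 2 are equivalent and each is ortho to one methoxyl and para to the other, so one equivalent should give a single monoiodide. The conditions are neutral to weakly acidic and non-enolising, which should keep the acetyl methyl group out of the reaction.

Step 3
Reactants: 3 1-[4-(benzyloxy)-2-iodo-3,5-dimethoxyphenyl]ethan-1-one
Product: 4 1-[4-(benzyloxy)-2-hydroxy-3,5-dimethoxyphenyl]ethan-1-one
Conditions: CuI (10 mol%), 1,10-phenanthroline (20 mol%), KOH, DMSO/H2O (1:1), 100 °C; then 1 M HCl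
Reagents that add atoms: potassium hydroxide, [K+].[OH-]
Why: Copper-catalysed Ullmann-type hydroxylation of an aryl iodide; the ortho acetyl group should assist by coordinating copper, and the product leaves the cycle as a phenoxide that is inert to further substitution or condensation.

Step 4
Reactants: 4 1-[4-(benzyloxy)-2-hydroxy-3,5-dimethoxyphenyl]ethan-1-one
Product: 5 1-[2,4-bis(benzyloxy)-3,5-dimethoxyphenyl]ethan-1-one
Conditions: BnBr, K2CO3, Bu4NI (cat.), DMF, 70 °C
Reagents that add atoms: benzyl bromide, BrCc1ccccc1
Why: Williamson etherification; the hydrogen-bonded ortho-hydroxy ketone needs gentle heating, and carbonate is too weak to enolise the methyl ketone, so alkylation should occur on oxygen only.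

Step 5
Reactants: 6 3,5-dihydroxy-4-methoxybenzoic acid
Product: 7 3,5-bis[(2,2-dimethylpropanoyl)oxy]-4-methoxybenzoic acid
Conditions: PivCl (2.5 equiv), NaOH (aq), THF/H2O, 0 °C, pH 10–11; then HCl (pH 2)
Reagents that add atoms: pivaloyl chloride, CC(C)(C)C(=O)Cl
Why: Schotten–Baumann acylation; the two phenoxides are acylated while the carboxylate stays as its sodium salt, and any mixed anhydride formed at the carboxyl group is hydrolysed again in the aqueous base.

Step 6
Reactants: 7 3,5-bis[(2,2-dimethylpropanoyl)oxy]-4-methoxybenzoic acid; 5 1-[2,4-bis(benzyloxy)-3,5-dimethoxyphenyl]ethan-1-one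
Product: 9 5-{3-[2,4-bis(benzyloxy)-3,5-dimethoxyphenyl]-3-oxopropanoyl}-2-methoxy-1,3-phenylene bis(2,2-dimethylpropanoate), via aroyl chloride 8 (not isolated)
Conditions: 7, (COCl)2, DMF (cat.), CH2Cl2, 0 °C to rt, evaporate; then 5, MgBr2·OEt2 (2.5 equiv), i-Pr2NEt (3 equiv), CH2Cl2, 0 °C to rt; 1 M HCl
Reagents that add atoms: none
Why: Crossed Claisen condensation by soft enolisation: MgBr2 activates the ketone so that the tertiary amine can deprotonate it, and the magnesium enolate is acylated on carbon by 8. The product is held as a magnesium diketonate, which should prevent a second acylation, and the hindered aryl pivalates and the benzyl ethers should survive these cold, weakly basic conditions.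

Step 7
Reactants: 9 5-{3-[2,4-bis(benzyloxy)-3,5-dimethoxyphenyl]-3-oxopropanoyl}-2-methoxy-1,3-phenylene bis(2,2-dimethylpropanoate)
Product: 10 5-[5,7-bis(benzyloxy)-6,8-dimethoxy-4-oxo-4H-chromen-2-yl]-2-methoxy-1,3-phenylene bis(2,2-dimethylpropanoate)
Conditions: graphite anode, platinum cathode, undivided cell, constant current (3 mA cm−2, 2.2 F mol−1), Bu4NBF4 (0.1 M), 2,6-lutidine (2 equiv), HFIP/CH2Cl2 (4:1), 0.01 M, rt
Reagents that add atoms: none
Why: Proposed new method: anodic dehydrogenative coupling of a 1,3-diketone enol O–H with an arene C–H to close a 4-pyranone is not established; the closest known reaction types are the anodic dehydrogenative lactonisation of biaryl-2-carboxylic acids and the anodic cyclisation of anilides to benzoxazoles, where an oxygen nucleophile likewise captures an anodically activated arene. The four alkoxy donors make ring A of 9, conjugated with the enol, the site of lowest oxidation potential, whereas ring B carries two acyloxy acceptors, so the first electron should leave ring A and give a radical cation that HFIP stabilises. C8a is the only hydrogen-bearing carbon of ring A and lies para to the C6 methoxyl and ortho to the C8 methoxyl, where hole density is high; once HFIP and the non-chelating lutidinium counter-ion have broken the internal hydrogen bond of the enol, the C2 oxygen can turn toward C8a and add in a six-membered closure (O1–C2–C3–C4–C4a–C8a, formally 6-exo-trig with respect to the C8–C8a π bond). Loss of a second electron and of the C8a proton to 2,6-lutidine restores aromaticity, and the protons are discharged as H2 at the cathode, so no chemical oxidant is present. Should the enolate be oxidised first, the electrophilic diketonyl radical carries spin on the same oxygen and should attack the same electron-rich carbon, so both pathways converge on 10. Addition of the oxygen to an alkoxy-bearing carbon of ring A is reversible and has no proton to lose, which should keep the closure at C8a. The pyranone withdraws electron density from ring A, so 10 should be harder to oxidise than 9, and the charge is limited to a little over 2 F mol−1 to spare the para-related O5/O8 pair; no stereocentre is formed.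

Step 8
Reactants: 10 5-[5,7-bis(benzyloxy)-6,8-dimethoxy-4-oxo-4H-chromen-2-yl]-2-methoxy-1,3-phenylene bis(2,2-dimethylpropanoate)
Product: 12 5,7-dihydroxy-2-(3,5-dihydroxy-4-methoxyphenyl)-6,8-dimethoxy-4H-chromen-4-one, via bisphenol 11 (not isolated)
Conditions: K2CO3 (3 equiv), MeOH/THF (1:1), rt; then AcOH, 10% Pd/C, H2 (1 atm), rt
Reagents that add atoms: none
Why: Base-mediated methanolysis (transesterification) of the two aryl pivalates, then, after buffering with acetic acid, hydrogenolysis of the two aryl benzyl ethers over Pd/C in the same flask. The three methyl ethers are inert to both, and the conjugated C2–C3 double bond of the flavone should resist hydrogen at 1 atm for the short time needed.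

## Compound list

1 | 1-(4-hydroxy-3,5-dimethoxyphenyl)ethan-1-one (acetosyringone) | CC(=O)c1cc(OC)c(O)c(OC)c1 | starting material
2 | 1-[4-(benzyloxy)-3,5-dimethoxyphenyl]ethan-1-one | CC(=O)c1cc(OC)c(OCc2ccccc2)c(OC)c1 | intermediate
3 | 1-[4-(benzyloxy)-2-iodo-3,5-dimethoxyphenyl]ethan-1-one | CC(=O)c1cc(OC)c(OCc2ccccc2)c(OC)c1I | intermediate
4 | 1-[4-(benzyloxy)-2-hydroxy-3,5-dimethoxyphenyl]ethan-1-one | CC(=O)c1cc(OC)c(OCc2ccccc2)c(OC)c1O | intermediate
5 | 1-[2,4-bis(benzyloxy)-3,5-dimethoxyphenyl]ethan-1-one | CC(=O)c1cc(OC)c(OCc2ccccc2)c(OC)c1OCc1ccccc1 | intermediate
6 | 3,5-dihydroxy-4-methoxybenzoic acid | COc1c(O)cc(C(=O)O)cc1O | starting material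
7 | 3,5-bis[(2,2-dimethylpropanoyl)oxy]-4-methoxybenzoic acid | COc1c(OC(=O)C(C)(C)C)cc(C(=O)O)cc1OC(=O)C(C)(C)C | intermediate
8 | 5-(chlorocarbonyl)-2-methoxy-1,3-phenylene bis(2,2-dimethylpropanoate) | COc1c(OC(=O)C(C)(C)C)cc(C(=O)Cl)cc1OC(=O)C(C)(C)C | intermediate (not isolated)
9 | 5-{3-[2,4-bis(benzyloxy)-3,5-dimethoxyphenyl]-3-oxopropanoyl}-2-methoxy-1,3-phenylene bis(2,2-dimethylpropanoate) | O=C(CC(=O)c1cc(OC(=O)C(C)(C)C)c(OC)c(OC(=O)C(C)(C)C)c1)c1cc(OC)c(OCc2ccccc2)c(OC)c1OCc1ccccc1 | intermediate
10 | 5-[5,7-bis(benzyloxy)-6,8-dimethoxy-4-oxo-4H-chromen-2-yl]-2-methoxy-1,3-phenylene bis(2,2-dimethylpropanoate) | O=c1cc(-c2cc(OC(=O)C(C)(C)C)c(OC)c(OC(=O)C(C)(C)C)c2)oc2c(OC)c(OCc3ccccc3)c(OC)c(OCc3ccccc3)c12 | intermediate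
11 | 5,7-bis(benzyloxy)-2-(3,5-dihydroxy-4-methoxyphenyl)-6,8-dimethoxy-4H-chromen-4-one | O=c1cc(-c2cc(O)c(OC)c(O)c2)oc2c(OC)c(OCc3ccccc3)c(OC)c(OCc3ccccc3)c12 | intermediate (not isolated)
12 | 5,7-dihydroxy-2-(3,5-dihydroxy-4-methoxyphenyl)-6,8-dimethoxy-4H-chromen-4-one | COc1c(O)cc(-c2cc(=O)c3c(O)c(OC)c(O)c(OC)c3o2)cc1O | target

## Step count and least certain steps

Total step count: 8. Longest linear sequence: 7 (steps 1, 2, 3, 4, 6, 7, 8); step 5 is the second branch.

Step 7 (key step, proposed new method).
- What may go wrong: electron transfer from the diketonate at its central carbon followed by intermolecular C–C dimerisation; addition of the enol oxygen to the benzyloxy-bearing ortho carbon with loss of the benzyl group, or cleavage of that benzyl ether in the radical cation followed by dehydrative closure in the wrong sense; over-oxidation of ring A with loss of O-alkyl groups toward a quinone; failure of the enol to leave its chelated conformation.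
- Fallback with known chemistry, from 5 back to 10: iodination of the last ring hydrogen of 5 (I2, AgO2CCF3, CH2Cl2) would give 1-[2,4-bis(benzyloxy)-6-iodo-3,5-dimethoxyphenyl]ethan-1-one F1. The soft-enolisation Claisen condensation of F1 with 8 would give 5-{3-[2,4-bis(benzyloxy)-6-iodo-3,5-dimethoxyphenyl]-3-oxopropanoyl}-2-methoxy-1,3-phenylene bis(2,2-dimethylpropanoate) F2. A copper-catalysed intramolecular Ullmann O-arylation of its enolate (CuI, 1,10-phenanthroline, K2CO3, DMF, 80 °C) would form the same O1–C8a bond and rejoin the route at 10.

Step 6.
- What may go wrong: acylation on the enolate oxygen or a second acylation; chelation-assisted cleavage of the benzyl ether ortho to the ketone by MgBr2; acyl transfer from a pivalate to the enolate.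
- Fallback, from 8 and 5 back to 9: reduction of 8 with LiAlH(Ot-Bu)3 (THF, −78 °C) would give 5-formyl-2-methoxy-1,3-phenylene bis(2,2-dimethylpropanoate) F3. Aldol addition of the lithium enolate of 5 (LDA, THF, −78 °C) would give racemic 5-{3-[2,4-bis(benzyloxy)-3,5-dimethoxyphenyl]-1-hydroxy-3-oxopropyl}-2-methoxy-1,3-phenylene bis(2,2-dimethylpropanoate) F4. Dess–Martin oxidation of the secondary alcohol would return to 9.

Step 3.
- What may go wrong: reductive loss of iodine, slow substitution at a carbon flanked by acetyl and methoxyl, or base-induced self-condensation of the methyl ketone in hot hydroxide.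
- Fallback, from 3 back to 4: Miyaura borylation (B2pin2, PdCl2(dppf), KOAc, dioxane, 90 °C) would give 1-[4-(benzyloxy)-3,5-dimethoxy-2-(4,4,5,5-tetramethyl-1,3,2-dioxaborolan-2-yl)phenyl]ethan-1-one F5. Oxidation of the C–B bond (NaBO3·4H2O, THF/H2O, rt) would give 4 under nearly neutral conditions.

Step 8.
- What may go wrong: stalling of the hydrogenolysis through catalyst poisoning in the salt-laden mixture, or saturation of the C2–C3 double bond on prolonged exposure to hydrogen.
- Fallback, from 10 back to 12: the methanolysis is worked up and 11 is isolated. Its benzyl ethers are then removed without hydrogen by Lewis-acid debenzylation (BCl3, pentamethylbenzene as cation scavenger, CH2Cl2, −78 °C), which should spare the methyl ethers and the pyranone. This fallback makes no new compound (F0).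

## Further compounds

F1 | step 7 | 1-[2,4-bis(benzyloxy)-6-iodo-3,5-dimethoxyphenyl]ethan-1-one | CC(=O)c1c(I)c(OC)c(OCc2ccccc2)c(OC)c1OCc1ccccc1
F2 | step 7 | 5-{3-[2,4-bis(benzyloxy)-6-iodo-3,5-dimethoxyphenyl]-3-oxopropanoyl}-2-methoxy-1,3-phenylene bis(2,2-dimethylpropanoate) | O=C(CC(=O)c1cc(OC(=O)C(C)(C)C)c(OC)c(OC(=O)C(C)(C)C)c1)c1c(I)c(OC)c(OCc2ccccc2)c(OC)c1OCc1ccccc1
F3 | step 6 | 5-formyl-2-methoxy-1,3-phenylene bis(2,2-dimethylpropanoate) | COc1c(OC(=O)C(C)(C)C)cc(C=O)cc1OC(=O)C(C)(C)C
F4 | step 6 | racemic 5-{3-[2,4-bis(benzyloxy)-3,5-dimethoxyphenyl]-1-hydroxy-3-oxopropyl}-2-methoxy-1,3-phenylene bis(2,2-dimethylpropanoate) | O=C(CC(O)c1cc(OC(=O)C(C)(C)C)c(OC)c(OC(=O)C(C)(C)C)c1)c1cc(OC)c(OCc2ccccc2)c(OC)c1OCc1ccccc1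
F5 | step 3 | 1-[4-(benzyloxy)-3,5-dimethoxy-2-(4,4,5,5-tetramethyl-1,3,2-dioxaborolan-2-yl)phenyl]ethan-1-one | CC(=O)c1cc(OC)c(OCc2ccccc2)c(OC)c1B1OC(C)(C)C(C)(C)O1
F0 | step 8 | none | none
A1 | alternative 1 | 2-[3,5-bis(benzyloxy)-4-methoxyphenyl]-5,8-dihydroxy-6-methoxy-7-(propan-2-yloxy)-4H-chromen-4-one | COc1c(O)c2c(=O)cc(-c3cc(OCc4ccccc4)c(OC)c(OCc4ccccc4)c3)oc2c(O)c1OC(C)C
A2 | alternative 1 | racemic 4-{6-[3,5-bis(benzyloxy)-4-methoxyphenyl]-4-oxo-4H-pyran-3-yl}-4-hydroxy-3-methoxy-2-(propan-2-yloxy)cyclobut-2-en-1-one | COC1=C(OC(C)C)C(=O)C1(O)c1coc(-c2cc(OCc3ccccc3)c(OC)c(OCc3ccccc3)c2)cc1=O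
A3 | alternative 1 | 3-methoxy-4-(propan-2-yloxy)cyclobut-3-ene-1,2-dione | COC1=C(OC(C)C)C(=O)C1=O
A4 | alternative 1 | 2-[3,5-bis(benzyloxy)-4-methoxyphenyl]-5-iodo-4H-pyran-4-one | COc1c(OCc2ccccc2)cc(-c2cc(=O)c(I)co2)cc1OCc1ccccc1
A5 | alternative 2 | 7-(benzyloxy)-2-[3,5-bis(benzyloxy)-4-methoxyphenyl]-5-hydroxy-6,8-dimethoxy-4H-chromen-4-one | O=c1cc(-c2cc(OCc3ccccc3)c(OC)c(OCc3ccccc3)c2)oc2c(OC)c(OCc3ccccc3)c(OC)c(O)c12
A6 | alternative 2 | 5-(benzyloxy)-2-iodo-4,6-dimethoxybenzene-1,3-diol | COc1c(O)c(I)c(O)c(OC)c1OCc1ccccc1
A7 | alternative 2 | 1,3-bis(benzyloxy)-5-ethynyl-2-methoxybenzene | C#Cc1cc(OCc2ccccc2)c(OC)c(OCc2ccccc2)c1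
A8 | alternative 2 | carbon monoxide | [C-]#[O+]
A9 | alternative 3 | 2-[3,5-bis(benzyloxy)-4-methoxyphenyl]-5,7-dihydroxy-6,8-dimethoxy-4H-chromen-4-one | COc1c(O)c(OC)c2oc(-c3cc(OCc4ccccc4)c(OC)c(OCc4ccccc4)c3)cc(=O)c2c1O
A10 | alternative 3 | racemic methyl 3-{6-[3,5-bis(benzyloxy)-4-methoxyphenyl]-2-(methoxymethyl)-4-oxo-4H-pyran-3-yl}-2-methoxy-3-oxopropanoate | COCc1oc(-c2cc(OCc3ccccc3)c(OC)c(OCc3ccccc3)c2)cc(=O)c1C(=O)C(OC)C(=O)OC
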